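## Retrosynthetic overview

1. The target is an eleven-ring poly(aryl ether) with no stereocentre (rings A to K from the 2,4,6-trihydroxyphenyl end): tetraoxygenated rings B, D, F, H, J alternate with pentaoxygenated rings C, E, G and I.
2. The strategy rests on ring G: five contiguous oxygens (C1 ether O to ring F, C2 ether O to ring H, C3–C5 hydroxyls) and one hydrogen (C6). C2–C5 are taken from dibenzyl squarate; C1 and C6 come from an (E)-2-aryloxyvinyl group that already carries ring F. The crowded F–O–G ether is therefore made as a vinyl ether, and ring G is closed by cyclobutenone-to-phenol ring expansion (C1–C2 bond).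
3. Rings C, E and I repeat ring G exactly, so the same ring-expansion product 26 (pair F–G) also serves as the pairs B–C, D–E and H–I.
4. The remaining five ethers all join a hindered phenol to an unhindered aryl triflate: 26 gives dimer triflate 30; 26 + 30 gives a tetramer, then triflate 33; ring A phenol 27 + 33 gives five rings; + 33 gives nine rings; + J–K triflate 41 gives eleven rings; hydrogenolysis of 28 benzyl ethers ends the route.
5. Ring formation: only the pentaoxygenated rings are built (step 12); rings A, B, D, F, H, J and K all derive from 3,4,5-trihydroxybenzaldehyde.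

Key step: step 12

Remark: the target has no stereocentre, so only alkene geometry has to be controlled; the carbinol carbon of 21–23 and the sp3 carbon of 25 form racemic and vanish on aromatization. Bn = benzyl, MOM = methoxymethyl, TIPS = tri(propan-2-yl)silyl, Tf = trifluoromethanesulfonyl.

## Route

Step 1
Reactants: 1 3,4,5-trihydroxybenzaldehyde
Product: 2 3,4,5-tris(benzyloxy)benzaldehyde
Conditions: BnBr, K2CO3, DMF, 60 °C
Reagents that add atoms: benzyl bromide, BrCc1ccccc1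
Why: Williamson ether synthesis; the three phenoxides are alkylated at the benzylic carbon and the aldehyde is inert to carbonate.

Step 2
Reactants: 2 3,4,5-tris(benzyloxy)benzaldehyde
Product: 4 3,4,5-tris(benzyloxy)phenol, via aryl formate 3 (not isolated)
Conditions: mCPBA, CH2Cl2, rt; then K2CO3 (cat.), MeOH, rt
Reagents that add atoms: 3-chloroperoxybenzoic acid, OOC(=O)c1cccc(Cl)c1
Why: Dakin-type Baeyer–Villiger oxidation; the electron-rich aryl group migrates to oxygen and methanolysis of the formate should release the phenol.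

Step 3
Reactants: 4 3,4,5-tris(benzyloxy)phenol
Product: 6 2,6-bis(benzyloxy)cyclohexa-2,5-diene-1,4-dione, via quinone hemiketal 5 (not isolated)
Conditions: PhI(OAc)2, MeCN–H2O, 0 °C
Reagents that add atoms: water, O
Why: Oxidative dealkylation of a para-alkoxyphenol by a trivalent iodine reagent; water adds at the oxidized C4 to give hemiketal 5, and loss of benzyl alcohol should leave the para-quinone.

Step 4
Reactants: 6 2,6-bis(benzyloxy)cyclohexa-2,5-diene-1,4-dione
Product: 7 2,6-bis(benzyloxy)benzene-1,4-diol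
Conditions: Na2S2O4, THF–H2O, rt, argon
Reagents that add atoms: none
Why: Two-electron reduction of the quinone to the hydroquinone by dithionite.

Step 5
Reactants: 7 2,6-bis(benzyloxy)benzene-1,4-diol
Product: 8 2,6-bis(benzyloxy)-4-(methoxymethoxy)phenol
Conditions: MOMCl (1.0 equiv), i-Pr2NEt, CH2Cl2, 0 °C, argon
Reagents that add atoms: chloromethyl methyl ether, COCCl
Why: Selective O-alkylation (MOM ether formation); the C4 hydroxyl, flanked by two ring hydrogens and the more acidic, should react ahead of the C1 hydroxyl buried between two benzyloxy groups.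

Step 6
Reactants: 8 2,6-bis(benzyloxy)-4-(methoxymethoxy)phenol; 9 trichloroethylene
Product: 11 1,3-bis(benzyloxy)-2-{[(E)-1,2-dichloroethenyl]oxy}-5-(methoxymethoxy)benzene, via dichloroacetylene 10 (not isolated)
Conditions: K2CO3, DMF, 70 °C
Reagents that add atoms: none
Why: Base-induced dehydrochlorination of 9 gives dichloroacetylene, and anti addition of the phenoxide across it (nucleophilic addition to a haloalkyne) sets the (E) geometry of the dichlorovinyl ether.

Step 7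
Reactants: 11 1,3-bis(benzyloxy)-2-{[(E)-1,2-dichloroethenyl]oxy}-5-(methoxymethoxy)benzene
Product: 14 1,3-bis(benzyloxy)-2-(ethynyloxy)-5-(methoxymethoxy)benzene, via chloroalkynyl ether 12 (not isolated), via lithium acetylide 13 (not isolated)
Conditions: n-BuLi (2.1 equiv), THF, −78 to −40 °C; then aq NH4Cl, −78 °C
Reagents that add atoms: none
Why: E2 dehydrochlorination followed by lithium–chlorine exchange and protonation (dichlorovinyl ether route to alkynyl ethers) should give the terminal ynol ether, both events outrunning ring lithiation at −78 °C; the product is used cold and at once.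

Step 8
Reactants: 14 1,3-bis(benzyloxy)-2-(ethynyloxy)-5-(methoxymethoxy)benzene
Product: 16 1,3-bis(benzyloxy)-2-{[(E)-2-iodoethenyl]oxy}-5-(methoxymethoxy)benzene, via alkenylzirconocene 15 (not isolated)
Conditions: Cp2Zr(H)Cl, THF, rt; then I2, 0 °C
Reagents that add atoms: iodine, II
Why: Hydrozirconation adds Zr–H syn with zirconium on the terminal carbon, and iodinolysis of the C–Zr bond proceeds with retention, so the (E)-iodovinyl ether should result.

Step 9
Reactants: 17 squaric acid; 18 benzyl alcohol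
Product: 19 3,4-bis(benzyloxy)cyclobut-3-ene-1,2-dione (dibenzyl squarate)
Conditions: BnOH (2.2 equiv in all), toluene, reflux, Dean–Stark removal of water
Reagents that add atoms: benzyl alcohol, OCc1ccccc1
Why: Self-catalysed azeotropic Fischer-type esterification of the strongly acidic vinylogous diacid, as used for other dialkyl squarates; each of the two acidic hydroxyls takes up one molecule of benzyl alcohol (two equivalents of 18 in all, the second entered above as reagent) and the two molecules of water formed are removed as the toluene azeotrope.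

Step 10
Reactants: 16 1,3-bis(benzyloxy)-2-{[(E)-2-iodoethenyl]oxy}-5-(methoxymethoxy)benzene; 19 dibenzyl squarate
Product: 22 2,3-bis(benzyloxy)-4-hydroxy-4-{(E)-2-[2,6-bis(benzyloxy)-4-(methoxymethoxy)phenoxy]ethenyl}cyclobut-2-en-1-one (racemic), via alkenyllithium 20 (not isolated), via lithium alkoxide 21 (not isolated)
Conditions: t-BuLi (2.0 equiv), Et2O, −78 °C; then 19, THF, −78 °C; aq NH4Cl, −78 °C
Reagents that add atoms: none
Why: Lithium–iodine exchange retains the alkene geometry and the alkenyllithium adds 1,2 to one of the two equivalent squarate carbonyls (organolithium addition to a squaric ester); the carbinol centre forms racemic and is destroyed in step 12.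

Step 11
Reactants: 22 the hydroxycyclobutenone of step 10
Product: 23 2,3,4-tris(benzyloxy)-4-{(E)-2-[2,6-bis(benzyloxy)-4-(methoxymethoxy)phenoxy]ethenyl}cyclobut-2-en-1-one (racemic)
Conditions: BnBr, Ag2O, 4 Å molecular sieves, CH2Cl2, rt, dark
Reagents that add atoms: benzyl bromide, BrCc1ccccc1
Why: Ag2O-promoted O-benzylation (Williamson-type, no free alkoxide, no acid) avoids alkoxide-triggered ring opening and acid-induced collapse of the carbinol to a cyclobutenedione.

Step 12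
Reactants: 23 2,3,4-tris(benzyloxy)-4-{(E)-2-[2,6-bis(benzyloxy)-4-(methoxymethoxy)phenoxy]ethenyl}cyclobut-2-en-1-one
Product: 26 2,3,4-tris(benzyloxy)-6-[2,6-bis(benzyloxy)-4-(methoxymethoxy)phenoxy]phenol, via dienylketene 24 (not isolated), via cyclohexadienone 25 (not isolated)
Conditions: toluene (degassed, 0.02 M), 110 °C, argon
Reagents that add atoms: none
Why: Heating should cleave the C1–C4 bond of the cyclobutenone by conrotatory 4π electrocyclic opening to dienylketene 24, which closes by disrotatory 6π electrocyclization between the ketene carbon and the aryloxy-bearing vinyl terminus (the C1–C2 bond of ring G) to dienone 25, and 25 enolizes to phenol 26. The closest known reaction type is the thermal ring expansion of 4-alkenyl-4-alkoxycyclobutenones derived from squaric esters to hydroquinone monoethers (Moore rearrangement). The one ring formed is six-membered and closes by a pericyclic 6π electrocyclization, not by an ionic cyclization. No stereocentre is created: the carbinol carbon of 23 becomes sp2 in 24 and the sp3 carbon of 25 is lost on enolization. The step needs torquoselectivity, which the donor benzyloxy group on C4 should secure by rotating outward so that the vinyl group turns inward toward the ketene, while the (E)-alkene keeps the aryloxy group away from the closing termini. Regiochemistry needs no control because the squarate skeleton fixes every oxygen: the ketene oxygen becomes the free C2 phenol between the C3 benzyl ether and the C1 ether to ring F, and the former carbinol oxygen stays benzylated at C5.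

Step 13
Reactants: 7 2,6-bis(benzyloxy)benzene-1,4-diol
Product: 27 2,4,6-tris(benzyloxy)phenol (ring A unit)
Conditions: BnBr (1.0 equiv), K2CO3, acetone, rt, argon
Reagents that add atoms: benzyl bromide, BrCc1ccccc1
Why: Williamson ether synthesis with the same site selectivity as step 5; the unhindered, more acidic C4 hydroxyl should be alkylated first.

Step 14
Reactants: 26 2,3,4-tris(benzyloxy)-6-[2,6-bis(benzyloxy)-4-(methoxymethoxy)phenoxy]phenol
Product: 28 {2,3,4-tris(benzyloxy)-6-[2,6-bis(benzyloxy)-4-(methoxymethoxy)phenoxy]phenoxy}tri(propan-2-yl)silane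
Conditions: TIPSOTf, 2,6-lutidine, CH2Cl2, 0 °C to rt
Reagents that add atoms: tri(propan-2-yl)silyl trifluoromethanesulfonate, CC(C)[Si](OS(=O)(=O)C(F)(F)F)(C(C)C)C(C)C
Why: Silylation of the hindered phenol with a silyl triflate; the TIPS ether should survive acidic MOM removal and the phosphate base of the coupling and later leave with fluoride without touching benzyl ethers.

Step 15
Reactants: 28 the TIPS ether of step 14
Product: 29 3,5-bis(benzyloxy)-4-{3,4,5-tris(benzyloxy)-2-[tri(propan-2-yl)silyloxy]phenoxy}phenol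
Conditions: HCl (cat.), MeOH–THF, 40 °C
Reagents that add atoms: none
Why: Acid-catalysed acetal methanolysis removes the aryl MOM ether as dimethoxymethane, while benzyl ethers and the hindered aryl silyl ether are stable to dilute HCl.

Step 16
Reactants: 29 the phenol of step 15
Product: 30 3,5-bis(benzyloxy)-4-{3,4,5-tris(benzyloxy)-2-[tri(propan-2-yl)silyloxy]phenoxy}phenyl trifluoromethanesulfonate
Conditions: Tf2O, pyridine, CH2Cl2, 0 °C
Reagents that add atoms: trifluoromethanesulfonic anhydride, O=S(=O)(OS(=O)(=O)C(F)(F)F)C(F)(F)F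
Why: O-Sulfonylation of the unhindered phenol gives the aryl triflate that serves as electrophile for C–O coupling.

Step 17
Reactants: 26 ring-pair phenol; 30 dimer triflate
Product: 31 four-ring ether TIPSO–[pentaoxygenated ring]–O–[tetraoxygenated ring]–O–[pentaoxygenated ring]–O–[tetraoxygenated ring]–OMOM (the triflate carbon of 30 bonded to the hindered oxygen of 26; 10 benzyl ethers)
Conditions: Pd2(dba)3, 2-di-tert-butylphosphino-2',4',6'-triisopropylbiphenyl (t-BuXPhos), K3PO4, toluene, 100 °C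
Reagents that add atoms: none
Why: Buchwald–Hartwig diaryl ether coupling: the unhindered aryl triflate adds oxidatively to zerovalent palladium, the phenoxide of 26 replaces triflate, and C–O reductive elimination is favoured by the bulky biarylphosphine and the di-ortho-substituted phenoxide.

Step 18
Reactants: 31 four-ring TIPS/MOM ether
Product: 32 four-ring phenol (31 with the MOM ether replaced by a free hydroxyl)
Conditions: HCl (cat.), MeOH–THF, 40 °C
Reagents that add atoms: none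
Why: Acid-catalysed acetal methanolysis of the aryl MOM ether, as in step 15.

Step 19
Reactants: 32 four-ring phenol
Product: 33 four-ring triflate (32 with the free hydroxyl converted to OTf)
Conditions: Tf2O, pyridine, CH2Cl2, 0 °C
Reagents that add atoms: trifluoromethanesulfonic anhydride, O=S(=O)(OS(=O)(=O)C(F)(F)F)C(F)(F)F
Why: O-Sulfonylation of the unhindered phenol, as in step 16.

Step 20
Reactants: 27 2,4,6-tris(benzyloxy)phenol; 33 four-ring triflate
Product: 34 TIPS ether of the five-ring phenol (rings A to E; ring A oxygen on C1 of ring B; silyl ether on the C2 oxygen of ring E; 13 benzyl ethers)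
Conditions: Pd2(dba)3, t-BuXPhos, K3PO4, toluene, 100 °C
Reagents that add atoms: none
Why: Buchwald–Hartwig diaryl ether coupling as in step 17, between the di-ortho-benzyloxy phenol 27 and the unhindered triflate carbon of 33.

Step 21
Reactants: 34 five-ring TIPS ether
Product: 35 five-ring phenol (rings A to E; free hindered hydroxyl on C2 of ring E)
Conditions: TBAF, AcOH, THF, 0 °C
Reagents that add atoms: none
Why: Fluoride-induced cleavage of the aryl silyl ether (Si–F bond formation); benzyl and diaryl ethers are untouched.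

Step 22
Reactants: 35 five-ring phenol; 33 four-ring triflate
Product: 36 TIPS ether of the nine-ring phenol (rings A to E joined through the ring E C2 oxygen to C1 of ring F; rings F, G, H and I from 33; 23 benzyl ethers)
Conditions: Pd2(dba)3, t-BuXPhos, K3PO4, toluene, 100 °C
Reagents that add atoms: none
Why: Buchwald–Hartwig diaryl ether coupling as in step 17, with the hindered ring E phenoxide as nucleophile.

Step 23
Reactants: 36 nine-ring TIPS ether
Product: 37 nine-ring phenol (free hindered hydroxyl on C2 of ring I)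
Conditions: TBAF, AcOH, THF, 0 °C
Reagents that add atoms: none
Why: Fluoride-induced desilylation, as in step 21.

Step 24
Reactants: 4 3,4,5-tris(benzyloxy)phenol
Product: 38 3,4,5-tris(benzyloxy)phenyl trifluoromethanesulfonate (ring K unit)
Conditions: Tf2O, pyridine, CH2Cl2, 0 °C
Reagents that add atoms: trifluoromethanesulfonic anhydride, O=S(=O)(OS(=O)(=O)C(F)(F)F)C(F)(F)F
Why: O-Sulfonylation of an unhindered phenol.

Step 25
Reactants: 8 2,6-bis(benzyloxy)-4-(methoxymethoxy)phenol; 38 3,4,5-tris(benzyloxy)phenyl triflate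
Product: 39 1,3-bis(benzyloxy)-5-(methoxymethoxy)-2-[3,4,5-tris(benzyloxy)phenoxy]benzene (rings J–K)
Conditions: Pd2(dba)3, t-BuXPhos, K3PO4, toluene, 100 °C
Reagents that add atoms: none
Why: Buchwald–Hartwig diaryl ether coupling as in step 17, on the simplest hindered phenol/triflate pair of the series.

Step 26
Reactants: 39 J–K MOM ether
Product: 40 3,5-bis(benzyloxy)-4-[3,4,5-tris(benzyloxy)phenoxy]phenol
Conditions: HCl (cat.), MeOH–THF, 40 °C
Reagents that add atoms: none
Why: Acid-catalysed acetal methanolysis of the aryl MOM ether.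

Step 27
Reactants: 40 J–K phenol
Product: 41 3,5-bis(benzyloxy)-4-[3,4,5-tris(benzyloxy)phenoxy]phenyl trifluoromethanesulfonate
Conditions: Tf2O, pyridine, CH2Cl2, 0 °C
Reagents that add atoms: trifluoromethanesulfonic anhydride, O=S(=O)(OS(=O)(=O)C(F)(F)F)C(F)(F)F
Why: O-Sulfonylation of the unhindered phenol.

Step 28
Reactants: 37 nine-ring phenol; 41 J–K triflate
Product: 42 octacosa-O-benzyl ether of the target (all 28 hydroxyls benzylated)
Conditions: Pd2(dba)3, t-BuXPhos, K3PO4, toluene, 100 °C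
Reagents that add atoms: none
Why: Buchwald–Hartwig diaryl ether coupling as in step 17; the small triflate 41 can be used in excess against the valuable phenol.

Step 29
Reactants: 42 octacosa-O-benzyl ether
Product: 43 CNP0245174.0 (target)
Conditions: H2 (1 atm), Pd/C (10% palladium on carbon), THF–MeOH, rt; filtration under argon
Reagents that add atoms: none
Why: Hydrogenolysis of all 28 benzyl aryl ethers over palladium; diaryl ether bonds are inert under these conditions and the air-sensitive polyphenol is kept under argon.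

## Compound list

1 | 3,4,5-trihydroxybenzaldehyde | O=Cc1cc(O)c(O)c(O)c1 | starting material
2 | 3,4,5-tris(benzyloxy)benzaldehyde | O=Cc1cc(OCc9ccccc9)c(OCc9ccccc9)c(OCc9ccccc9)c1 | intermediate
3 | 3,4,5-tris(benzyloxy)phenyl formate | O=COc1cc(OCc9ccccc9)c(OCc9ccccc9)c(OCc9ccccc9)c1 | intermediate (not isolated)
4 | 3,4,5-tris(benzyloxy)phenol | Oc1cc(OCc9ccccc9)c(OCc9ccccc9)c(OCc9ccccc9)c1 | intermediate
5 | 3,4,5-tris(benzyloxy)-4-hydroxycyclohexa-2,5-dien-1-one | O=C1C=C(OCc9ccccc9)C(O)(OCc9ccccc9)C(OCc9ccccc9)=C1 | intermediate (not isolated)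
6 | 2,6-bis(benzyloxy)cyclohexa-2,5-diene-1,4-dione | O=C1C=C(OCc9ccccc9)C(=O)C(OCc9ccccc9)=C1 | intermediate
7 | 2,6-bis(benzyloxy)benzene-1,4-diol | Oc1cc(OCc9ccccc9)c(O)c(OCc9ccccc9)c1 | intermediate
8 | 2,6-bis(benzyloxy)-4-(methoxymethoxy)phenol | COCOc1cc(OCc9ccccc9)c(O)c(OCc9ccccc9)c1 | intermediate
9 | trichloroethylene | ClC=C(Cl)Cl | starting material
10 | dichloroacetylene | ClC#CCl | intermediate (not isolated)
11 | 1,3-bis(benzyloxy)-2-{[(E)-1,2-dichloroethenyl]oxy}-5-(methoxymethoxy)benzene | COCOc1cc(OCc9ccccc9)c(O/C(Cl)=C\Cl)c(OCc9ccccc9)c1 | intermediate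
12 | 1,3-bis(benzyloxy)-2-[(chloroethynyl)oxy]-5-(methoxymethoxy)benzene | COCOc1cc(OCc9ccccc9)c(OC#CCl)c(OCc9ccccc9)c1 | intermediate (not isolated)
13 | {[2,6-bis(benzyloxy)-4-(methoxymethoxy)phenoxy]ethynyl}lithium | COCOc1cc(OCc9ccccc9)c(OC#C[Li])c(OCc9ccccc9)c1 | intermediate (not isolated)
14 | 1,3-bis(benzyloxy)-2-(ethynyloxy)-5-(methoxymethoxy)benzene | COCOc1cc(OCc9ccccc9)c(OC#C)c(OCc9ccccc9)c1 | intermediate
15 | chloro{(E)-2-[2,6-bis(benzyloxy)-4-(methoxymethoxy)phenoxy]ethenyl}bis(cyclopentadienyl)zirconium | COCOc1cc(OCc9ccccc9)c(O/C=C/[Zr](Cl)(C2C=CC=C2)C2C=CC=C2)c(OCc9ccccc9)c1 | intermediate (not isolated)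
16 | 1,3-bis(benzyloxy)-2-{[(E)-2-iodoethenyl]oxy}-5-(methoxymethoxy)benzene | COCOc1cc(OCc9ccccc9)c(O/C=C/I)c(OCc9ccccc9)c1 | intermediate
17 | squaric acid | OC1=C(O)C(=O)C1=O | starting material
18 | benzyl alcohol | OCc1ccccc1 | starting material
19 | 3,4-bis(benzyloxy)cyclobut-3-ene-1,2-dione | O=C1C(=O)C(OCc9ccccc9)=C1OCc9ccccc9 | intermediate
20 | {(E)-2-[2,6-bis(benzyloxy)-4-(methoxymethoxy)phenoxy]ethenyl}lithium | COCOc1cc(OCc9ccccc9)c(O/C=C/[Li])c(OCc9ccccc9)c1 | intermediate (not isolated)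
21 | lithium alkoxide of 22 (racemic) | O=C1C(OCc9ccccc9)=C(OCc9ccccc9)C1(O[Li])/C=C/Oc3c(OCc9ccccc9)cc(OCOC)cc3OCc9ccccc9 | intermediate (not isolated)
22 | 2,3-bis(benzyloxy)-4-hydroxy-4-{(E)-2-[2,6-bis(benzyloxy)-4-(methoxymethoxy)phenoxy]ethenyl}cyclobut-2-en-1-one (racemic) | O=C1C(OCc9ccccc9)=C(OCc9ccccc9)C1(O)/C=C/Oc3c(OCc9ccccc9)cc(OCOC)cc3OCc9ccccc9 | intermediate
23 | 2,3,4-tris(benzyloxy)-4-{(E)-2-[2,6-bis(benzyloxy)-4-(methoxymethoxy)phenoxy]ethenyl}cyclobut-2-en-1-one (racemic) | O=C1C(OCc9ccccc9)=C(OCc9ccccc9)C1(OCc9ccccc9)/C=C/Oc3c(OCc9ccccc9)cc(OCOC)cc3OCc9ccccc9 | intermediate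
24 | (3Z,5E)-2,3,4-tris(benzyloxy)-6-[2,6-bis(benzyloxy)-4-(methoxymethoxy)phenoxy]hexa-1,3,5-trien-1-one | O=C=C(OCc9ccccc9)/C(OCc9ccccc9)=C(\C=C\Oc3c(OCc9ccccc9)cc(OCOC)cc3OCc9ccccc9)OCc9ccccc9 | intermediate (not isolated)
25 | 2,3,4-tris(benzyloxy)-6-[2,6-bis(benzyloxy)-4-(methoxymethoxy)phenoxy]cyclohexa-2,4-dien-1-one (racemic) | O=C1C(OCc9ccccc9)=C(OCc9ccccc9)C(OCc9ccccc9)=CC1Oc3c(OCc9ccccc9)cc(OCOC)cc3OCc9ccccc9 | intermediate (not isolated)
26 | 2,3,4-tris(benzyloxy)-6-[2,6-bis(benzyloxy)-4-(methoxymethoxy)phenoxy]phenol | Oc4c(OCc9ccccc9)c(OCc9ccccc9)c(OCc9ccccc9)cc4Oc3c(OCc9ccccc9)cc(OCOC)cc3OCc9ccccc9 | intermediate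
27 | 2,4,6-tris(benzyloxy)phenol | Oc1c(OCc9ccccc9)cc(OCc9ccccc9)cc1OCc9ccccc9 | intermediate
28 | {2,3,4-tris(benzyloxy)-6-[2,6-bis(benzyloxy)-4-(methoxymethoxy)phenoxy]phenoxy}tri(propan-2-yl)silane | CC(C)[Si](C(C)C)(C(C)C)Oc1c(OCc9ccccc9)c(OCc9ccccc9)c(OCc9ccccc9)cc1Oc2c(OCc9ccccc9)cc(OCOC)cc2OCc9ccccc9 | intermediate
29 | 3,5-bis(benzyloxy)-4-{3,4,5-tris(benzyloxy)-2-[tri(propan-2-yl)silyloxy]phenoxy}phenol | CC(C)[Si](C(C)C)(C(C)C)Oc1c(OCc9ccccc9)c(OCc9ccccc9)c(OCc9ccccc9)cc1Oc2c(OCc9ccccc9)cc(O)cc2OCc9ccccc9 | intermediate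
30 | 3,5-bis(benzyloxy)-4-{3,4,5-tris(benzyloxy)-2-[tri(propan-2-yl)silyloxy]phenoxy}phenyl trifluoromethanesulfonate | CC(C)[Si](C(C)C)(C(C)C)Oc1c(OCc9ccccc9)c(OCc9ccccc9)c(OCc9ccccc9)cc1Oc2c(OCc9ccccc9)cc(OS(=O)(=O)C(F)(F)F)cc2OCc9ccccc9 | intermediate
31 | four-ring TIPS/MOM ether (hindered oxygen of 26 on the former triflate carbon of 30) | CC(C)[Si](C(C)C)(C(C)C)Oc1c(OCc9ccccc9)c(OCc9ccccc9)c(OCc9ccccc9)cc1Oc3c(OCc9ccccc9)cc(Oc1c(OCc9ccccc9)c(OCc9ccccc9)c(OCc9ccccc9)cc1Oc2c(OCc9ccccc9)cc(OCOC)cc2OCc9ccccc9)cc3OCc9ccccc9 | intermediate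
32 | four-ring phenol (31 without MOM) | CC(C)[Si](C(C)C)(C(C)C)Oc1c(OCc9ccccc9)c(OCc9ccccc9)c(OCc9ccccc9)cc1Oc3c(OCc9ccccc9)cc(Oc1c(OCc9ccccc9)c(OCc9ccccc9)c(OCc9ccccc9)cc1Oc2c(OCc9ccccc9)cc(O)cc2OCc9ccccc9)cc3OCc9ccccc9 | intermediate
33 | four-ring triflate (triflate of 32) | CC(C)[Si](C(C)C)(C(C)C)Oc1c(OCc9ccccc9)c(OCc9ccccc9)c(OCc9ccccc9)cc1Oc3c(OCc9ccccc9)cc(Oc1c(OCc9ccccc9)c(OCc9ccccc9)c(OCc9ccccc9)cc1Oc2c(OCc9ccccc9)cc(OS(=O)(=O)C(F)(F)F)cc2OCc9ccccc9)cc3OCc9ccccc9 | intermediate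
34 | TIPS ether of the five-ring phenol (rings A to E) | CC(C)[Si](C(C)C)(C(C)C)Oc1c(OCc9ccccc9)c(OCc9ccccc9)c(OCc9ccccc9)cc1Oc3c(OCc9ccccc9)cc(Oc1c(OCc9ccccc9)c(OCc9ccccc9)c(OCc9ccccc9)cc1Oc2c(OCc9ccccc9)cc(Oc1c(OCc9ccccc9)cc(OCc9ccccc9)cc1OCc9ccccc9)cc2OCc9ccccc9)cc3OCc9ccccc9 | intermediate
35 | five-ring phenol (rings A to E, free hydroxyl on ring E C2) | Oc1c(OCc9ccccc9)c(OCc9ccccc9)c(OCc9ccccc9)cc1Oc3c(OCc9ccccc9)cc(Oc1c(OCc9ccccc9)c(OCc9ccccc9)c(OCc9ccccc9)cc1Oc2c(OCc9ccccc9)cc(Oc1c(OCc9ccccc9)cc(OCc9ccccc9)cc1OCc9ccccc9)cc2OCc9ccccc9)cc3OCc9ccccc9 | intermediate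
36 | TIPS ether of the nine-ring phenol | CC(C)[Si](C(C)C)(C(C)C)Oc1c(OCc9ccccc9)c(OCc9ccccc9)c(OCc9ccccc9)cc1Oc5c(OCc9ccccc9)cc(Oc1c(OCc9ccccc9)c(OCc9ccccc9)c(OCc9ccccc9)cc1Oc4c(OCc9ccccc9)cc(Oc1c(OCc9ccccc9)c(OCc9ccccc9)c(OCc9ccccc9)cc1Oc3c(OCc9ccccc9)cc(Oc1c(OCc9ccccc9)c(OCc9ccccc9)c(OCc9ccccc9)cc1Oc2c(OCc9ccccc9)cc(Oc1c(OCc9ccccc9)cc(OCc9ccccc9)cc1OCc9ccccc9)cc2OCc9ccccc9)cc3OCc9ccccc9)cc4OCc9ccccc9)cc5OCc9ccccc9 | intermediate
37 | nine-ring phenol (free hydroxyl on C2 of ring I) | Oc1c(OCc9ccccc9)c(OCc9ccccc9)c(OCc9ccccc9)cc1Oc5c(OCc9ccccc9)cc(Oc1c(OCc9ccccc9)c(OCc9ccccc9)c(OCc9ccccc9)cc1Oc4c(OCc9ccccc9)cc(Oc1c(OCc9ccccc9)c(OCc9ccccc9)c(OCc9ccccc9)cc1Oc3c(OCc9ccccc9)cc(Oc1c(OCc9ccccc9)c(OCc9ccccc9)c(OCc9ccccc9)cc1Oc2c(OCc9ccccc9)cc(Oc1c(OCc9ccccc9)cc(OCc9ccccc9)cc1OCc9ccccc9)cc2OCc9ccccc9)cc3OCc9ccccc9)cc4OCc9ccccc9)cc5OCc9ccccc9 | intermediate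
38 | 3,4,5-tris(benzyloxy)phenyl trifluoromethanesulfonate | FC(F)(F)S(=O)(=O)Oc1cc(OCc9ccccc9)c(OCc9ccccc9)c(OCc9ccccc9)c1 | intermediate
39 | 1,3-bis(benzyloxy)-5-(methoxymethoxy)-2-[3,4,5-tris(benzyloxy)phenoxy]benzene | COCOc1cc(OCc9ccccc9)c(Oc2cc(OCc9ccccc9)c(OCc9ccccc9)c(OCc9ccccc9)c2)c(OCc9ccccc9)c1 | intermediate
40 | 3,5-bis(benzyloxy)-4-[3,4,5-tris(benzyloxy)phenoxy]phenol | Oc1cc(OCc9ccccc9)c(Oc2cc(OCc9ccccc9)c(OCc9ccccc9)c(OCc9ccccc9)c2)c(OCc9ccccc9)c1 | intermediate
41 | 3,5-bis(benzyloxy)-4-[3,4,5-tris(benzyloxy)phenoxy]phenyl trifluoromethanesulfonate | FC(F)(F)S(=O)(=O)Oc1cc(OCc9ccccc9)c(Oc2cc(OCc9ccccc9)c(OCc9ccccc9)c(OCc9ccccc9)c2)c(OCc9ccccc9)c1 | intermediate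
42 | octacosa-O-benzyl ether of the target | c9ccccc9COc7cc(Oc6c(OCc9ccccc9)cc(Oc1c(OCc9ccccc9)c(OCc9ccccc9)c(OCc9ccccc9)cc1Oc5c(OCc9ccccc9)cc(Oc1c(OCc9ccccc9)c(OCc9ccccc9)c(OCc9ccccc9)cc1Oc4c(OCc9ccccc9)cc(Oc1c(OCc9ccccc9)c(OCc9ccccc9)c(OCc9ccccc9)cc1Oc3c(OCc9ccccc9)cc(Oc1c(OCc9ccccc9)c(OCc9ccccc9)c(OCc9ccccc9)cc1Oc2c(OCc9ccccc9)cc(Oc1c(OCc9ccccc9)cc(OCc9ccccc9)cc1OCc9ccccc9)cc2OCc9ccccc9)cc3OCc9ccccc9)cc4OCc9ccccc9)cc5OCc9ccccc9)cc6OCc9ccccc9)cc(OCc9ccccc9)c7OCc9ccccc9 | intermediate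
43 | CNP0245174.0 | Oc1cc(O)c(Oc2cc(O)c(Oc3cc(O)c(O)c(O)c3Oc3cc(O)c(Oc4cc(O)c(O)c(O)c4Oc4cc(O)c(Oc5cc(O)c(O)c(O)c5Oc5cc(O)c(Oc6cc(O)c(O)c(O)c6Oc6cc(O)c(Oc7cc(O)c(O)c(O)c7)c(O)c6)c(O)c5)c(O)c4)c(O)c3)c(O)c2)c(O)c1 | target

## Step count and risks

Total step count: 29. Longest linear sequence: 23 steps (steps 1–8, 10–12, 14–23, 28, 29).

Steps most likely to fail:

**Step 10.** The (E)-2-aryloxyvinyllithium 20 may lose lithium aryloxide by anti β-elimination, or the base may metalate ring F next to the MOM ether, before carbonyl addition takes place. The fallback sets out from 11 and 19 and keeps the ring expansion. Compound 11 is treated with n-BuLi (2.1 equiv, THF, −78 °C) to give acetylide 13, which is not protonated but added directly to 19. This forms the lithium alkoxide of the alkynyl carbinol F1, and NH4Cl quench gives 2,3-bis(benzyloxy)-4-hydroxy-4-{[2,6-bis(benzyloxy)-4-(methoxymethoxy)phenoxy]ethynyl}cyclobut-2-en-1-one F2. BnBr/Ag2O then gives the 4-benzyloxy alkynylcyclobutenone F3. Partial hydrogenation over Pd/CaCO3 poisoned with Pb(OAc)2 and quinoline gives the (Z)-alkenylcyclobutenone F4. Heating F4 in toluene as in step 12 should pass through the (3Z,5Z)-dienylketene F5 and dienone 25, whose ring closure tolerates a cis-substituted terminus as aryl groups do, and rejoin the route at 26.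

**Step 12.** Ring opening with the benzyloxy group turned inward would give a ketene that cannot close; it may then be consumed by dimerization or by [2+2] addition to the enol ether, and long heating may erode the aryl vinyl ether. The fallback sets out from carbinol 22, whose free hydroxyl has the stronger outward preference. Heating 22 in degassed toluene (110 °C) should give, by way of the hydroxy dienylketene F6 and the hydroxy cyclohexadienone F7, the hydroquinone 2,3-bis(benzyloxy)-5-[2,6-bis(benzyloxy)-4-(methoxymethoxy)phenoxy]benzene-1,4-diol F8. Benzylation of F8 with BnBr (1.0 equiv), K2CO3, acetone under argon should occur at the C1 hydroxyl, which lies between a benzyloxy group and a ring hydrogen. The C4 hydroxyl, between a benzyloxy and the aryloxy group, stays free, which brings the route back at 26.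

**Step 28 (the same concern applies to steps 17, 20, 22 and 25).** C–O reductive elimination from the crowded arylpalladium phenoxide may be slower than S–O cleavage of the triflate by phosphate or phenoxide, which returns phenol 40 and stalls the coupling. The fallback sets out from 41 and replaces palladium-mediated C–O bond formation by copper-mediated oxidative coupling. Miyaura borylation (bis(pinacolato)diboron, PdCl2(dppf), KOAc, dioxane, 80 °C) gives the pinacol boronate F9. Cleavage with NaIO4, NH4OAc in acetone–H2O gives the boronic acid F10. Chan–Lam coupling of F10 with phenol 37 (Cu(OAc)2, pyridine, 4 Å molecular sieves, CH2Cl2, air, rt) should then give 42, where the route is rejoined.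

## Further compounds

F1 | step 10 | lithium alkoxide of F2 (racemic) | O=C1C(OCc9ccccc9)=C(OCc9ccccc9)C1(O[Li])C#COc3c(OCc9ccccc9)cc(OCOC)cc3OCc9ccccc9
F2 | step 10 | 2,3-bis(benzyloxy)-4-hydroxy-4-{[2,6-bis(benzyloxy)-4-(methoxymethoxy)phenoxy]ethynyl}cyclobut-2-en-1-one (racemic) | O=C1C(OCc9ccccc9)=C(OCc9ccccc9)C1(O)C#COc3c(OCc9ccccc9)cc(OCOC)cc3OCc9ccccc9
F3 | step 10 | 2,3,4-tris(benzyloxy)-4-{[2,6-bis(benzyloxy)-4-(methoxymethoxy)phenoxy]ethynyl}cyclobut-2-en-1-one (racemic) | O=C1C(OCc9ccccc9)=C(OCc9ccccc9)C1(OCc9ccccc9)C#COc3c(OCc9ccccc9)cc(OCOC)cc3OCc9ccccc9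
F4 | step 10 | 2,3,4-tris(benzyloxy)-4-{(Z)-2-[2,6-bis(benzyloxy)-4-(methoxymethoxy)phenoxy]ethenyl}cyclobut-2-en-1-one (racemic) | O=C1C(OCc9ccccc9)=C(OCc9ccccc9)C1(OCc9ccccc9)/C=C\Oc3c(OCc9ccccc9)cc(OCOC)cc3OCc9ccccc9
F5 | step 10 | (3Z,5Z)-2,3,4-tris(benzyloxy)-6-[2,6-bis(benzyloxy)-4-(methoxymethoxy)phenoxy]hexa-1,3,5-trien-1-one | O=C=C(OCc9ccccc9)/C(OCc9ccccc9)=C(\C=C/Oc3c(OCc9ccccc9)cc(OCOC)cc3OCc9ccccc9)OCc9ccccc9
F6 | step 12 | (3Z,5E)-2,3-bis(benzyloxy)-4-hydroxy-6-[2,6-bis(benzyloxy)-4-(methoxymethoxy)phenoxy]hexa-1,3,5-trien-1-one | O=C=C(OCc9ccccc9)/C(OCc9ccccc9)=C(\C=C\Oc3c(OCc9ccccc9)cc(OCOC)cc3OCc9ccccc9)O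
F7 | step 12 | 2,3-bis(benzyloxy)-4-hydroxy-6-[2,6-bis(benzyloxy)-4-(methoxymethoxy)phenoxy]cyclohexa-2,4-dien-1-one (racemic) | O=C1C(OCc9ccccc9)=C(OCc9ccccc9)C(O)=CC1Oc3c(OCc9ccccc9)cc(OCOC)cc3OCc9ccccc9
F8 | step 12 | 2,3-bis(benzyloxy)-5-[2,6-bis(benzyloxy)-4-(methoxymethoxy)phenoxy]benzene-1,4-diol | Oc4c(OCc9ccccc9)c(OCc9ccccc9)c(O)cc4Oc3c(OCc9ccccc9)cc(OCOC)cc3OCc9ccccc9
F9 | step 28 | 2-{3,5-bis(benzyloxy)-4-[3,4,5-tris(benzyloxy)phenoxy]phenyl}-4,4,5,5-tetramethyl-1,3,2-dioxaborolane | CC1(C)OB(OC1(C)C)c2cc(OCc9ccccc9)c(Oc3cc(OCc9ccccc9)c(OCc9ccccc9)c(OCc9ccccc9)c3)c(OCc9ccccc9)c2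
F10 | step 28 | {3,5-bis(benzyloxy)-4-[3,4,5-tris(benzyloxy)phenoxy]phenyl}boronic acid | OB(O)c2cc(OCc9ccccc9)c(Oc3cc(OCc9ccccc9)c(OCc9ccccc9)c(OCc9ccccc9)c3)c(OCc9ccccc9)c2
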